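**Plan**

- Locants (daucane skeleton): C1 quaternary CH3 carbon, C2 CH–O-angeloyl, C4 C(OH)i-Pr, C5 ring-fusion CH, C6 CH–O-anisoyl, C8 olefinic C–CH3. Ring A is C1–C5, ring B the seven-membered ring, α the face of the C1 methyl. Ring B holds an oxygenated two-carbon unit C6–C7 between C5 and C8; without it, what remains is a 2-methylcyclopentenone (C5=C8–C9=O) fused to ring A at C1–C5, an enone that can take up C6–C7 by [2+2] photocycloaddition.
- Retrosynthesis: the O2 and O6 esters are cut first, then the C4–i-Pr bond and the C6 carbinol (from a ketal). Ring B is contracted by re-forming C5–C8. The cyclobutane is cut at C5–C6 and C7–C8 into a bicyclo[3.3.0]octenone and 1,1-diethoxyethene. The enone is cut by retro-Pauson–Khand to an enyne, and the enyne at C2–C3 by retro-aldol to methacrolein and pent-3-yn-2-one.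
- Forward: the chain is joined by aldol reaction. Ring A and the cyclopentenone arise together in the Pauson–Khand reaction. The cyclobutane is added across C5=C8, and reductive cleavage of C5–C8 expands the five-membered ring to ring B.
- Stereochemistry: C2 comes from the Ipc2BCl aldol and C1 from the Pauson–Khand reaction (methyl cis to both silyloxy groups). C5 is set by β-face protonation of the C4 enolate, C4 by β-face organocerium attack, and C6 by hydride delivery from the C4 hydroxyl.

Key step: step 6

Assumption: (−)-Ipc2BCl is taken to deliver the methyl ketone enolate to the Re face of methacrolein; if the sense is the reverse, the (+)-reagent is used and only the Ipc descriptors of 3 and of the isopinocampheol change.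

**Route**

Step 1
Reactants: 1 methacrolein; 2 pent-3-yn-2-one
Product: 4 (R)-6-hydroxy-7-methyloct-7-en-2-yn-4-one, via boron enolate 3 (not isolated)
Conditions: 2, (−)-Ipc2BCl, Et3N, Et2O, 0 °C; then 1, −78 → −20 °C; H2O2, pH 7 buffer, MeOH, 0 °C
Reagents that add atoms: none
Why: Diisopinocampheylboron-mediated aldol reaction, in which the kinetic boron enolate of the methyl ketone should add to the Re face of the non-enolisable aldehyde in a cyclic transition state and so set the carbinol carbon (later C2) as R.

Step 2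
Reactants: 4 (R)-6-hydroxy-7-methyloct-7-en-2-yn-4-one
Product: 5 (R)-6-(tert-butyldimethylsilyloxy)-7-methyloct-7-en-2-yn-4-one
Conditions: TBSOTf, 2,6-lutidine, CH2Cl2, −78 °C
Reagents that add atoms: tert-butyldimethylsilyl triflate, CC(C)(C)[Si](C)(C)OS(=O)(=O)C(F)(F)F
Why: Silyl ether formation with a silyl triflate and a hindered pyridine base at low temperature protects O2 for the whole route without retro-aldol cleavage or β-elimination of the β-hydroxy ynone.

Step 3
Reactants: 5 (R)-6-(tert-butyldimethylsilyloxy)-7-methyloct-7-en-2-yn-4-one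
Product: 6 (4S,6R)-6-(tert-butyldimethylsilyloxy)-7-methyloct-7-en-2-yn-4-ol
Conditions: Ru[(S,S)-TsNCH(Ph)CH(Ph)NH](p-cymene) (cat.), i-PrOH, rt
Reagents that add atoms: none
Why: Noyori asymmetric transfer hydrogenation of an alkynyl ketone, in which the catalyst alone (alkyne as the large π substituent) should set the propargylic carbinol (later C4) as S and leave the alkyne, the alkene and the silyl ether untouched.

Step 4
Reactants: 6 (4S,6R)-6-(tert-butyldimethylsilyloxy)-7-methyloct-7-en-2-yn-4-ol
Product: 7 (4S,6R)-6-(tert-butyldimethylsilyloxy)-7-methyl-4-(triethylsilyloxy)oct-7-en-2-yne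
Conditions: TESCl, imidazole, CH2Cl2, 0 °C
Reagents that add atoms: chlorotriethylsilane, CC[Si](CC)(CC)Cl
Why: Silylation of the propargylic alcohol with a group more labile than the tert-butyldimethylsilyl ether, so that O4 can later be freed alone and the alcohol cannot add to the ketene acetal of step 6.

Step 5
Reactants: 7 (4S,6R)-6-(tert-butyldimethylsilyloxy)-7-methyl-4-(triethylsilyloxy)oct-7-en-2-yne
Product: 8 bicyclo[3.3.0]octenone (C5=C8 enone; C9 ketone; 8-CH3; 1α-CH3; 2α-OTBS; 4α-OTES)
Conditions: Co2(CO)8 (20 mol %), tetramethylthiourea (cat.), CO (1 atm), toluene, 70 °C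
Reagents that add atoms: carbon monoxide, [C-]#[O+]
Why: Intramolecular Pauson–Khand [2+2+1] reaction of the 1,6-enyne, which closes ring A and the cyclopentenone at once; both silyloxy groups should sit exo in the metallacycle, which places the methyl group of the new quaternary C1 cis to both.

Step 6
Reactants: 8 bicyclo[3.3.0]octenone (C5=C8 enone; C9 ketone; 8-CH3; 1α-CH3; 2α-OTBS; 4α-OTES); 9 1,1-diethoxyethene
Product: 10 cyclobutane-fused tricyclic ketone (new bonds C5–C6 and C7–C8; 6,6-diethoxy; C6 α at C5; C9 ketone; 4α-OTES; 2α-OTBS)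
Conditions: hν (365 nm, Pyrex), 9 (10 equiv), CH2Cl2, −20 °C
Reagents that add atoms: none
Why: Excitation of the enone (n→π*) and intersystem crossing give the triplet, which adds to the electron-rich alkene to a triplet 1,4-biradical that closes to the cyclobutane after spin inversion. The closest known reaction type is the head-to-tail [2+2] photocycloaddition of cyclopentenones with 1,1-dialkoxyethenes. One ring is closed, the cyclobutane C5–C6–C7–C8, by intermolecular [2+2] annulation across the enone C=C, the second bond forming by recombination of the 1,4-biradical (four-membered ring closure). C5 and C8 become quaternary stereocentres: C5 is controlled by the angular methyl at C1, because only addition on the methyl face keeps the bicyclo[3.3.0]octane cis-fused, and C8 follows from the obligatory cis fusion of the four-membered to the five-membered ring. The step needs regioselectivity (the acetal carbon C6 on the enone β-carbon C5, the CH2 carbon C7 on C8), which the donor alkene and the excited-state polarity of the enone should secure, and chemoselectivity for the enone, secured because the silyl ethers and the saturated ketone product do not absorb at 365 nm. C5 and C8 are planarised again in step 10, so what is carried on from here is the constitution.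

Step 7
Reactants: 10 cyclobutane-fused tricyclic ketone (6,6-diethoxy; C9 ketone; 4α-OTES; 2α-OTBS)
Product: 12 C9 p-toluenesulfonylhydrazone of the 4α-hydroxy tricyclic ketone, via hydroxy ketone 11 (not isolated)
Conditions: PPTS (cat.), EtOH, rt; then TsNHNH2, 4 Å MS, 60 °C
Reagents that add atoms: p-toluenesulfonyl hydrazide, Cc1ccc(cc1)S(=O)(=O)NN
Why: Acid-catalysed ethanolysis of the triethylsilyl ether followed by hydrazone formation at the only ketone, with ethanol as solvent so that exchange at the diethyl ketal is degenerate and with molecular sieves to take up the water.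

Step 8
Reactants: 12 C9 p-toluenesulfonylhydrazone of the 4α-hydroxy tricyclic ketone
Product: 14 tricyclic alkenol (C9=C10; 4α-OH; 6,6-diethoxy; 2α-OTBS), via alkenyllithium 13 (not isolated)
Conditions: n-BuLi (3.5 equiv), TMEDA, THF, −78 → 0 °C; then H2O
Reagents that add atoms: none
Why: Shapiro reaction, in which C10 carries the only α-hydrogens so that the alkenyllithium and hence the olefin can form only between C9 and C10, while the C4 alkoxide, the ketal and the silyl ether are inert to the base.

Step 9
Reactants: 14 tricyclic alkenol (C9=C10; 4α-OH; 6,6-diethoxy; 2α-OTBS)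
Product: 15 tricyclic ketone (C4 ketone; C9=C10; 6,6-diethoxy; 2α-OTBS)
Conditions: Dess–Martin periodinane, pyridine, CH2Cl2, 0 °C → rt
Reagents that add atoms: none
Why: Dess–Martin oxidation of the secondary alcohol under buffered conditions, which should spare the ketal, the silyl ether and the strained vinylcyclobutane and puts a carbonyl group next to C5 for the ring expansion.

Step 10
Reactants: 15 tricyclic ketone (C4 ketone; C9=C10; 6,6-diethoxy; 2α-OTBS)
Product: 17 trans-fused hydroazulenone (C4 ketone; 6,6-diethoxy; C8=C9; 5β-H; 2α-OTBS), via lithium enolate 16 (not isolated)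
Conditions: Li, NH3(l), THF, −78 °C; then NH4Cl
Reagents that add atoms: none
Why: Dissolving-metal reductive cleavage of an α-cyclobutyl ketone, in which the C4 ketyl breaks the cyclobutane bond C5–C8 that lies outside ring A and gives an allyl radical (the other bond, C5–C6, would give a less stabilised radical), the allyl anion over C8–C9–C10 is protonated by ammonia at its less substituted end C10 as in the reduction of 1,3-dienes to leave the C8=C9 olefin, and the C4 enolate is protonated on quench from the β face opposite the C1 methyl and the C2 silyloxy group, which should give the trans ring fusion.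

Step 11
Reactants: 17 trans-fused hydroazulenone (C4 ketone; 6,6-diethoxy; C8=C9; 5β-H; 2α-OTBS)
Product: 18 tertiary alcohol (4α-OH; 4β-isopropyl; 6,6-diethoxy; C8=C9; 2α-OTBS)
Conditions: i-PrMgCl, CeCl3, THF, −78 °C; aq. NH4Cl
Reagents that add atoms: isopropylmagnesium chloride, CC(C)[Mg]Cl
Why: Organocerium 1,2-addition to an enolisable ketone, the weakly basic reagent avoiding enolisation and loss of ethoxide, with attack from the β face opposite the C5–C6 bond, the C1 methyl and the C2 silyloxy group so that the hydroxyl ends α.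

Step 12
Reactants: 18 tertiary alcohol (4α-OH; 4β-isopropyl; 6,6-diethoxy; C8=C9; 2α-OTBS)
Product: 19 β-hydroxy ketone (C6 ketone; 4α-OH; C8=C9; 2α-OTBS)
Conditions: PPTS (cat.), acetone/H2O, rt
Reagents that add atoms: water, O
Why: Mild acid-catalysed hydrolysis of the acyclic ketal to the C6 ketone under conditions that should leave the silyl ether, the tertiary aldol-type alcohol and the β,γ-position of the olefin unchanged.

Step 13
Reactants: 19 β-hydroxy ketone (C6 ketone; 4α-OH; C8=C9; 2α-OTBS)
Product: 20 4α,6β-diol (C8=C9; 2α-OTBS)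
Conditions: Me4NBH(OAc)3, MeCN/AcOH, −30 °C
Reagents that add atoms: none
Why: Evans–Saksena reduction, in which the C4 hydroxyl binds the triacetoxyborohydride and delivers hydride to the α face of the C6 carbonyl, which should give the 6β alcohol (anti-1,3-diol).

Step 14
Reactants: 20 4α,6β-diol (C8=C9; 2α-OTBS); 21 4-methoxybenzoyl chloride
Product: 22 6β-(4-methoxybenzoate) (4α-OH; 2α-OTBS)
Conditions: pyridine, DMAP (cat.), CH2Cl2, 0 °C → rt
Reagents that add atoms: none
Why: Esterification of the secondary C6 alcohol with an acid chloride, the hindered tertiary C4 alcohol being unreactive under these conditions.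

Step 15
Reactants: 22 6β-(4-methoxybenzoate) (4α-OH; 2α-OTBS)
Product: 23 2α,4α-diol 6β-(4-methoxybenzoate)
Conditions: HF·pyridine, pyridine, THF, 0 °C → rt
Reagents that add atoms: none
Why: Fluoride-mediated cleavage of the silyl ether with buffered HF·pyridine, which should not touch the aryl ester, the olefin or the tertiary alcohol.

Step 16
Reactants: 23 2α,4α-diol 6β-(4-methoxybenzoate); 24 angelic acid
Product: 26 CNP0204191.1 (target), via mixed anhydride 25 (not isolated)
Conditions: 24, 2,4,6-trichlorobenzoyl chloride, Et3N, toluene, rt; then 23, 80 °C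
Reagents that add atoms: none
Why: Yamaguchi esterification through the mixed anhydride, in which the hindered aroyl carbonyl directs the C2 alcohol to the angeloyl carbonyl and the absence of a nucleophilic catalyst at moderate temperature should keep the Z olefin from isomerising, the tertiary alcohol staying free.

**Compound list**

1 | methacrolein | CC(=C)C=O | starting material
2 | pent-3-yn-2-one | CC#CC(C)=O | starting material
3 | boron enolate: pent-1-en-3-yn-2-yl diisopinocampheylborinate (Ipc from (+)-α-pinene) | C=C(C#CC)OB([C@@H]1C[C@@H]2C[C@H]([C@H]1C)C2(C)C)[C@@H]1C[C@@H]2C[C@H]([C@H]1C)C2(C)C | intermediate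
4 | (R)-6-hydroxy-7-methyloct-7-en-2-yn-4-one | CC#CC(=O)C[C@@H](O)C(C)=C | intermediate
5 | (R)-6-(tert-butyldimethylsilyloxy)-7-methyloct-7-en-2-yn-4-one | CC#CC(=O)C[C@@H](O[Si](C)(C)C(C)(C)C)C(C)=C | intermediate
6 | (4S,6R)-6-(tert-butyldimethylsilyloxy)-7-methyloct-7-en-2-yn-4-ol | CC#C[C@@H](O)C[C@@H](O[Si](C)(C)C(C)(C)C)C(C)=C | intermediate
7 | (4S,6R)-6-(tert-butyldimethylsilyloxy)-7-methyl-4-(triethylsilyloxy)oct-7-en-2-yne | CC#C[C@@H](O[Si](CC)(CC)CC)C[C@@H](O[Si](C)(C)C(C)(C)C)C(C)=C | intermediate
8 | bicyclo[3.3.0]octenone: cyclopentenone (C5=C8, C9=O, C10) fused at C1–C5 to ring A; 8-CH3; 1-CH3, 2-OTBS and 4-OTES all on the α face | O=C1C[C@@]2(C)[C@H](O[Si](C)(C)C(C)(C)C)C[C@H](O[Si](CC)(CC)CC)C2=C1C | intermediate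
9 | 1,1-diethoxyethene (ketene diethyl acetal) | C=C(OCC)OCC | starting material
10 | tricyclic ketone: cyclobutane C5–C6–C7–C8 on the bicyclo[3.3.0]octanone; 6,6-diethoxy; C5–C6 bond cis to the C1 methyl; cyclobutane cis-fused to the cyclopentanone; C9 ketone; 4α-OTES; 2α-OTBS | O=C1C[C@@]2(C)[C@H](O[Si](C)(C)C(C)(C)C)C[C@H](O[Si](CC)(CC)CC)[C@]23C(OCC)(OCC)C[C@]13C | intermediate
11 | hydroxy ketone: 10 without the triethylsilyl group (4α-OH) | O=C1C[C@@]2(C)[C@H](O[Si](C)(C)C(C)(C)C)C[C@H](O)[C@]23C(OCC)(OCC)C[C@]13C | intermediate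
12 | C9 p-toluenesulfonylhydrazone of 11 (N–N syn to C10) | Cc1ccc(cc1)S(=O)(=O)N/N=C1\C[C@@]2(C)[C@H](O[Si](C)(C)C(C)(C)C)C[C@H](O)[C@]23C(OCC)(OCC)C[C@]13C | intermediate
13 | alkenyllithium: C9-lithio C9=C10 olefin, lithium C4 alkoxide | [Li]C1=C[C@@]2(C)[C@H](O[Si](C)(C)C(C)(C)C)C[C@H](O[Li])[C@]23C(OCC)(OCC)C[C@]13C | intermediate
14 | tricyclic alkenol: cyclopentene C9=C10; 4α-OH; 6,6-diethoxy; 2α-OTBS | C1=C[C@@]2(C)[C@H](O[Si](C)(C)C(C)(C)C)C[C@H](O)[C@]23C(OCC)(OCC)C[C@]13C | intermediate
15 | tricyclic ketone: C4 ketone; C9=C10; 6,6-diethoxy; 2α-OTBS | C1=C[C@@]2(C)[C@H](O[Si](C)(C)C(C)(C)C)CC(=O)[C@]23C(OCC)(OCC)C[C@]13C | intermediate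
16 | lithium enolate C4(OLi)=C5 of 17 | CC(C)(C)[Si](C)(C)O[C@@H]1CC(O[Li])=C2C(OCC)(OCC)CC(C)=CC[C@]21C | intermediate
17 | trans-fused hydroazulenone: C4 ketone in ring A; 6,6-diethoxy and C8=C9 (8-CH3) in ring B; 5β-H trans to 1α-CH3; 2α-OTBS | CC(C)(C)[Si](C)(C)O[C@@H]1CC(=O)[C@@H]2C(OCC)(OCC)CC(C)=CC[C@]21C | intermediate
18 | tertiary alcohol: 4α-OH, 4β-isopropyl; otherwise as 17 | CC(C)(C)[Si](C)(C)O[C@@H]1C[C@@](O)(C(C)C)[C@@H]2C(OCC)(OCC)CC(C)=CC[C@]21C | intermediate
19 | β-hydroxy ketone: C6 ketone, 4α-OH, 4β-isopropyl, C8=C9, 2α-OTBS | CC(C)(C)[Si](C)(C)O[C@@H]1C[C@@](O)(C(C)C)[C@@H]2C(=O)CC(C)=CC[C@]21C | intermediate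
20 | diol: 4α-OH, 6β-OH, 2α-OTBS | CC(C)(C)[Si](C)(C)O[C@@H]1C[C@@](O)(C(C)C)[C@@H]2[C@@H](O)CC(C)=CC[C@]21C | intermediate
21 | 4-methoxybenzoyl chloride | COc1ccc(cc1)C(Cl)=O | starting material
22 | 6β-(4-methoxybenzoate), 4α-OH, 2α-OTBS | CC(C)(C)[Si](C)(C)O[C@@H]1C[C@@](O)(C(C)C)[C@@H]2[C@@H](OC(=O)c3ccc(OC)cc3)CC(C)=CC[C@]21C | intermediate
23 | 2α,4α-diol 6β-(4-methoxybenzoate) | O[C@@H]1C[C@@](O)(C(C)C)[C@@H]2[C@@H](OC(=O)c3ccc(OC)cc3)CC(C)=CC[C@]21C | intermediate
24 | angelic acid, (Z)-2-methylbut-2-enoic acid | C/C=C(/C)C(O)=O | starting material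
25 | mixed anhydride: angelic 2,4,6-trichlorobenzoic anhydride | C/C=C(/C)C(=O)OC(=O)c1c(Cl)cc(Cl)cc1Cl | intermediate
26 | CNP0204191.1, (1R,2R,4R,5S,6S)-2-angeloyloxy-4-hydroxydauc-8-en-6-yl 4-methoxybenzoate | C/C=C(/C)C(=O)O[C@@H]1C[C@@](O)(C(C)C)[C@@H]2[C@@H](OC(=O)c3ccc(OC)cc3)CC(C)=CC[C@]21C | target

**Step count and risks**

Total: 16 steps. Longest linear sequence: 16 steps (from 1 and 2).

Steps most likely to fail:

Step 10. The allyl anion may be protonated at its tertiary end C8 instead of C10, which would leave the olefin at C9=C10. The C4 enolate may also be protonated from the α face (cis ring fusion) or lose ethoxide. Fallback: the C9 carbon is kept as a sulfonylhydrazone through the ring expansion, so that no allyl anion arises and the olefin is made afterwards. From 12, Dess–Martin periodinane and pyridine oxidise the C4 alcohol to the tricyclic keto sulfonylhydrazone F1. SmI2, HMPA and t-BuOH in THF at −78 °C then cleave C5–C8 from the C4 ketyl, the C8 radical being held as a 1-azaallyl radical by the C=N group, and give the ring-expanded keto sulfonylhydrazone F2. i-PrMgCl/CeCl3 (one further equivalent for the N–H) adds to C4 and gives the carbinol sulfonylhydrazone F3. An aprotic Bamford–Stevens reaction (NaOMe, diglyme, 140 °C) makes the C9 carbene, whose 1,2-shift of the tertiary C8 hydrogen gives the C8=C9 olefin, and the route is rejoined at 18.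

Step 6. Cycloaddition at the hindered tetrasubstituted enone may be slow, so that the acid- and moisture-sensitive ketene acetal is lost by hydrolysis or polymerisation during long irradiation. Fallback: the two-carbon unit is brought in as a robust enol ester and the ketal is made afterwards. From 8, irradiation (365 nm) in CH2Cl2/vinyl acetate gives the cyclobutyl acetate F4 (both C6 epimers); K2CO3 in MeOH gives the cyclobutanol F5; Dess–Martin periodinane gives the cyclobutanone F6. HC(OEt)3, EtOH and PPTS ketalise the strained four-ring ketone only and remove the triethylsilyl group, which gives 11 and rejoins the route within step 7.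

Step 16. Acylation of the neopentyl-type C2 alcohol may be slow enough for the Z-angeloyl unit to isomerise to the E (tigloyl) ester. Fallback: the Z olefin is built on the ester already in place. From 23, DCC/DMAP coupling with 2-[bis(2,2,2-trifluoroethoxy)phosphoryl]propanoic acid gives the phosphonate ester F7. A Still–Gennari olefination (KHMDS, 18-crown-6, THF, −78 °C, then acetaldehyde) gives 26 directly.

Further compounds
F1 | step 10 | tricyclic keto sulfonylhydrazone (C4 ketone; C9 p-toluenesulfonylhydrazone; 6,6-diethoxy; 2α-OTBS) | Cc1ccc(cc1)S(=O)(=O)N/N=C1\C[C@@]2(C)[C@H](O[Si](C)(C)C(C)(C)C)CC(=O)[C@]23C(OCC)(OCC)C[C@]13C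
F2 | step 10 | ring-expanded keto sulfonylhydrazone (C4 ketone; 5β-H; 8-CH3 at sp3 C8, either epimer; C9 p-toluenesulfonylhydrazone) | CC(C)(C)[Si](C)(C)O[C@@H]1CC(=O)[C@@H]2C(OCC)(OCC)CC(C)C(=NNS(=O)(=O)c3ccc(C)cc3)C[C@]21C
F3 | step 10 | carbinol sulfonylhydrazone (4α-OH; 4β-isopropyl; C9 p-toluenesulfonylhydrazone) | CC(C)(C)[Si](C)(C)O[C@@H]1C[C@@](O)(C(C)C)[C@@H]2C(OCC)(OCC)CC(C)C(=NNS(=O)(=O)c3ccc(C)cc3)C[C@]21C
F4 | step 6 | cyclobutyl acetate (6-OAc, both epimers; C9 ketone; 4α-OTES; 2α-OTBS) | O=C1C[C@@]2(C)[C@H](O[Si](C)(C)C(C)(C)C)C[C@H](O[Si](CC)(CC)CC)[C@]23C(OC(C)=O)C[C@]13C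
F5 | step 6 | cyclobutanol (6-OH, both epimers; C9 ketone; 4α-OTES; 2α-OTBS) | O=C1C[C@@]2(C)[C@H](O[Si](C)(C)C(C)(C)C)C[C@H](O[Si](CC)(CC)CC)[C@]23C(O)C[C@]13C
F6 | step 6 | cyclobutanone (C6 ketone; C9 ketone; 4α-OTES; 2α-OTBS) | O=C1C[C@@]2(C)[C@H](O[Si](C)(C)C(C)(C)C)C[C@H](O[Si](CC)(CC)CC)[C@]23C(=O)C[C@]13C
F7 | step 16 | 2α-O-{2-[bis(2,2,2-trifluoroethoxy)phosphoryl]propanoyl} ester of 23 | CC(C(=O)O[C@@H]1C[C@@](O)(C(C)C)[C@@H]2[C@@H](OC(=O)c3ccc(OC)cc3)CC(C)=CC[C@]21C)P(=O)(OCC(F)(F)F)OCC(F)(F)F
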